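All constants were drawn at random within sensible limits; the flask was simulated.

Teal carries 0.600 of violet's initiator on the charge, but less than that, 0.437, once the impurity is subtracted.

common to all: free monomer 2.0 M; impurity 2.9 mM; time 20 min

|  | initiator |
|---|---|
| violet | 10 mM |
| teal | 6.0 mM |

    2 initiator → spent initiator B (k1 = 2.54 M⁻¹ s⁻¹)
    initiator + impurity → spent initiator A (k2 = 9800 M⁻¹ s⁻¹)
    free monomer + initiator → living end + monomer in chains (k3 = 0.124 M⁻¹ s⁻¹)
    free monomer + living end → monomer in chains + living end, rate k4*[living end]*[free monomer] (k4 = 113 M⁻¹ s⁻¹)
    monomer in chains + living end → free monomer + living end, rate k5*[living end] as long as [monomer in chains] is above zero (k5 = 117 s⁻¹)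

1. which of the two ends with the longer chains by the average number of monomer units in a chain (chains begun, living or dead) ("neither" if they lie within 10%) (violet / teal / neither)
2. average number of monomer units in a chain (chains begun, living or dead) at the end, violet
3. average number of monomer units in a chain (chains begun, living or dead) at the end, teal

- where a step has two of a species, its rate is k times that concentration squared, and two are used at each turn
- the average divides the monomer in chains by the number of chains begun, living and dead together
- run time (violet): 20 min

1. Impurity first. Each initiator meets the impurity at 28.4 s⁻¹ and starts a chain at 0.248 s⁻¹, so the impurity is served first. We subtract it whole, and call the remainder n: 7.10 mM in violet, 3.10 mM in teal.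

2. Balance. Per living end, growth goes at 113 M⁻¹ s⁻¹ times the free monomer and loss at 117 s⁻¹. They balance at M* = 1.04 M, the equilibrium monomer concentration, which lies below the charge. Teal, with fewer living ends, approaches it in about 2.85 s, and initiator lasts about 7.79 s at M*. Both times are far shorter than the run, so we expect balance by the end.

3. The number. Let Λ = (charged free monomer − M*)/n. Violet gives 136 and teal 311. Λ is the monomer that can enter chains per chain that can begin, our length number. Teal comes out longer, by a factor 2.29, well outside the margin of 10%.

4. The test. Initiator also destroys itself in pairs. Reckoned with n as the initiator and the charged free monomer, that loss over chain starting is 0.145 in violet and 0.0635 in teal. Violet's ratio is larger than teal's, so we expect both lengths a little above Λ, violet's further. Violet's ratio is smaller than teal's lead in Λ, so we expect the order to stand.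

The forecast says teal, with 146 for violet and 325 for teal, since “the average length is set by the number of chains, which favours teal”.

The flask gives teal: 148 in violet and 322 in teal, which are 1.09 and 1.04 times Λ. Violet already reads 148 after 2.00 min. A neighbour like violet but charged with 0.50 M of free monomer stands below M*, so its Λ is negative, −76.1, and that flask ends with an average of 0.0334 monomer units per chain.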